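**Plan**

- Retrosynthesis: the three aryl O–CH2OCH3 acetals are cut first. Both bonds of the ketone carbon are then cut together, C(=O)–CH2 of the propanone chain and C(=O)–C6 of the chroman, which leads to carbon monoxide, a 2-arylethylborane (from a vinylarene) and a C6 iodide. Last come the aryl–prenyl bond and the vinyl C=C of ring B, and the C6–I, C4a–C4 and O1–C2 bonds of ring A.
- Forward: the dihydropyran ring is annulated onto phloroglucinol first, then ring A is MOM-protected and iodinated at C6. Ring B is dressed (O-methyl, MOM, prenyl, vinyl) on a bromocatechol aldehyde. One pot of hydroboration and carbonylative coupling joins chain, carbonyl carbon and ring A, and acid frees the three phenols.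
- Enabling feature: the ketone carbon is a single carbon between C6 of ring A and an unbranched CH2–CH2 link to ring B. C6 is flanked by the oxygen-bearing C5 and C7, which direct metalation there and later favour CO insertion over direct coupling. The CH2–CH2 link is the anti-Markovnikov footprint of a vinyl group that 9-BBN-H can tell from the trisubstituted prenyl alkene.
- Stereochemistry (remark): the target has no stereocentre and its only C=C bond carries two identical methyl groups, so no configuration has to be set.

Key step: step 8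

**Route**

Step 1
Reactants: 1 phloroglucinol (benzene-1,3,5-triol); 2 isoprene (2-methylbuta-1,3-diene)
Product: 3 2,2-dimethylchroman-5,7-diol
Conditions: Amberlyst 15 (sulfonic acid resin), THF/heptane, 65 °C, 1 in excess
Reagents that add atoms: none
Why: acid-catalysed Friedel–Crafts C-prenylation of the symmetric triol followed by Markovnikov addition of the neighbouring phenol to the tertiary cation (chroman annulation) should give a single mono-chroman, the excess of 1 limiting a second annulation.

Step 2
Reactants: 3 2,2-dimethylchroman-5,7-diol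
Product: 4 5,7-bis(methoxymethoxy)-2,2-dimethylchroman
Conditions: NaH, MOMCl, DMF, 0 °C to rt
Reagents that add atoms: chloromethyl methyl ether (MOMCl), COCCl
Why: Williamson-type O-alkylation of both phenoxides with the hard electrophile MOMCl should give the bis-acetal, which protects the phenols and provides the directing groups for step 3.

Step 3
Reactants: 4 5,7-bis(methoxymethoxy)-2,2-dimethylchroman
Product: 6 6-iodo-5,7-bis(methoxymethoxy)-2,2-dimethylchroman, via aryllithium 5 (not isolated)
Conditions: n-BuLi, THF, 0 °C; then I2, THF, −78 °C to rt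
Reagents that add atoms: iodine, II
Why: directed ortho-metalation should favour C6–H, which lies between two MOM ethers whose distal oxygens can both chelate lithium, over C8–H (one MOM ether and the ring oxygen), and iodine then quenches the aryllithium.

Step 4
Reactants: 7 3-bromo-4,5-dihydroxybenzaldehyde
Product: 8 3-bromo-5-hydroxy-4-methoxybenzaldehyde
Conditions: MeI (1 equiv), Li2CO3, DMF, 40 °C
Reagents that add atoms: iodomethane, CI
Why: regioselective Williamson etherification, since the C4 hydroxyl (para to the formyl group, ortho to bromine) is the more acidic one and a weak base should form and methylate only its mono-phenoxide.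

Step 5
Reactants: 8 3-bromo-5-hydroxy-4-methoxybenzaldehyde
Product: 9 3-bromo-4-methoxy-5-(methoxymethoxy)benzaldehyde
Conditions: MOMCl, K2CO3, acetone, 0 °C to rt
Reagents that add atoms: chloromethyl methyl ether (MOMCl), COCCl
Why: O-alkylation (MOM ether formation) of the remaining phenol masks the acidic O–H before the borane and palladium steps and allows one common deprotection at the end.

Step 6
Reactants: 9 3-bromo-4-methoxy-5-(methoxymethoxy)benzaldehyde; 10 4,4,5,5-tetramethyl-2-(3-methylbut-2-en-1-yl)-1,3,2-dioxaborolane (prenylboronic acid pinacol ester)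
Product: 11 4-methoxy-3-(methoxymethoxy)-5-(3-methylbut-2-en-1-yl)benzaldehyde
Conditions: PdCl2(IPent)(3-chloropyridine) (IPent = 1,3-bis[2,6-di(pentan-3-yl)phenyl]imidazol-2-ylidene), KOH (aq.), THF, 65 °C
Reagents that add atoms: none
Why: Suzuki–Miyaura allyl–aryl coupling in which the bulky carbene ligand on palladium should steer reductive elimination to the unsubstituted allyl terminus, giving the linear prenyl arene and leaving the non-enolisable aldehyde intact.

Step 7
Reactants: 11 4-methoxy-3-(methoxymethoxy)-5-(3-methylbut-2-en-1-yl)benzaldehyde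
Product: 12 5-ethenyl-2-methoxy-1-(methoxymethoxy)-3-(3-methylbut-2-en-1-yl)benzene
Conditions: Ph3PCH3Br, KOtBu, THF, 0 °C to rt
Reagents that add atoms: methyltriphenylphosphonium bromide, C[P+](c1ccccc1)(c1ccccc1)c1ccccc1.[Br-]
Why: Wittig methylenation of an aromatic aldehyde with the unstabilised ylide is reliable and touches neither the acetal nor the prenyl group.

Step 8
Reactants: 12 5-ethenyl-2-methoxy-1-(methoxymethoxy)-3-(3-methylbut-2-en-1-yl)benzene; 6 6-iodo-5,7-bis(methoxymethoxy)-2,2-dimethylchroman
Product: 14 1-[5,7-bis(methoxymethoxy)-2,2-dimethylchroman-6-yl]-3-[4-methoxy-3-(methoxymethoxy)-5-(3-methylbut-2-en-1-yl)phenyl]propan-1-one, via alkylborane 13 (not isolated)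
Conditions: 9-BBN-H (1.05 equiv), THF, 0 °C to rt; then 6, PdCl2(dppf) (5 mol %), powdered K3PO4, CO (1 atm), THF/dioxane, 55 °C
Reagents that add atoms: carbon monoxide, [C-]#[O+]; 9-borabicyclo[3.3.1]nonane (9-BBN-H), B1C2CCCC1CCC2 (its boron and carbon atoms stay only in intermediate 13)
Why: anti-Markovnikov syn-hydroboration of the vinyl group gives the primary alkylborane 13; zerovalent palladium (formed from PdCl2(dppf)) then adds to the C6–I bond of 6, CO inserts to give the aroyl–palladium species, phosphate-activated 13 transfers its primary alkyl group, and reductive elimination forms the C(=O)–CH2 bond, so that both bonds to the carbonyl carbon arise in one operation. The closest known reaction type is the carbonylative Suzuki–Miyaura coupling of aryl iodides with B-alkyl-9-BBN reagents made in situ from terminal alkenes. No ring is closed and no stereocentre is formed. The step needs the vinyl group to react in preference to the trisubstituted prenyl alkene and boron to go to the terminal carbon, both of which the bulk of 9-BBN-H and the monosubstituted, donor-substituted styrene should secure. It also needs ketone formation in preference to direct aryl–alkyl coupling, which the two ortho oxygen substituents at C5 and C7 should secure by slowing transmetalation at the arylpalladium stage while the electron-rich aryl group migrates readily to CO.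

Step 9
Reactants: 14 1-[5,7-bis(methoxymethoxy)-2,2-dimethylchroman-6-yl]-3-[4-methoxy-3-(methoxymethoxy)-5-(3-methylbut-2-en-1-yl)phenyl]propan-1-one
Product: 15 1-(5,7-dihydroxy-2,2-dimethylchroman-6-yl)-3-[3-hydroxy-4-methoxy-5-(3-methylbut-2-en-1-yl)phenyl]propan-1-one (CNP0408176.0)
Conditions: HCl (1.25 M in MeOH), MeOH/THF, rt
Reagents that add atoms: none
Why: acid-catalysed transacetalisation to methanol should remove all three MOM groups, while the prenyl group has no ortho hydroxyl to cyclise onto and dilute acid at room temperature should leave its alkene untouched.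

**Compound list**

1 | phloroglucinol (benzene-1,3,5-triol) | Oc1cc(O)cc(O)c1 | starting material
2 | isoprene (2-methylbuta-1,3-diene) | C=CC(C)=C | starting material
3 | 2,2-dimethylchroman-5,7-diol | CC1(C)CCc2c(O)cc(O)cc2O1 | intermediate
4 | 5,7-bis(methoxymethoxy)-2,2-dimethylchroman | COCOc1cc(OCOC)c2CCC(C)(C)Oc2c1 | intermediate
5 | [5,7-bis(methoxymethoxy)-2,2-dimethylchroman-6-yl]lithium | COCOc1cc2OC(C)(C)CCc2c(OCOC)c1[Li] | intermediate
6 | 6-iodo-5,7-bis(methoxymethoxy)-2,2-dimethylchroman | COCOc1cc2OC(C)(C)CCc2c(OCOC)c1I | intermediate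
7 | 3-bromo-4,5-dihydroxybenzaldehyde | O=Cc1cc(O)c(O)c(Br)c1 | starting material
8 | 3-bromo-5-hydroxy-4-methoxybenzaldehyde | COc1c(O)cc(C=O)cc1Br | intermediate
9 | 3-bromo-4-methoxy-5-(methoxymethoxy)benzaldehyde | COCOc1cc(C=O)cc(Br)c1OC | intermediate
10 | 4,4,5,5-tetramethyl-2-(3-methylbut-2-en-1-yl)-1,3,2-dioxaborolane | CC(C)=CCB1OC(C)(C)C(C)(C)O1 | starting material
11 | 4-methoxy-3-(methoxymethoxy)-5-(3-methylbut-2-en-1-yl)benzaldehyde | COCOc1cc(C=O)cc(CC=C(C)C)c1OC | intermediate
12 | 5-ethenyl-2-methoxy-1-(methoxymethoxy)-3-(3-methylbut-2-en-1-yl)benzene | COCOc1cc(C=C)cc(CC=C(C)C)c1OC | intermediate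
13 | 9-{2-[4-methoxy-3-(methoxymethoxy)-5-(3-methylbut-2-en-1-yl)phenyl]ethyl}-9-borabicyclo[3.3.1]nonane | COCOc1cc(CCB2C3CCCC2CCC3)cc(CC=C(C)C)c1OC | intermediate
14 | 1-[5,7-bis(methoxymethoxy)-2,2-dimethylchroman-6-yl]-3-[4-methoxy-3-(methoxymethoxy)-5-(3-methylbut-2-en-1-yl)phenyl]propan-1-one | COCOc1cc(CCC(=O)c2c(OCOC)cc3OC(C)(C)CCc3c2OCOC)cc(CC=C(C)C)c1OC | intermediate
15 | 1-(5,7-dihydroxy-2,2-dimethylchroman-6-yl)-3-[3-hydroxy-4-methoxy-5-(3-methylbut-2-en-1-yl)phenyl]propan-1-one | COc1c(O)cc(CCC(=O)c2c(O)cc3c(c2O)CCC(C)(C)O3)cc1CC=C(C)C | target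

**Step count**

Total steps: 9 (ring A branch steps 1–3, ring B branch steps 4–7, union step 8, deprotection step 9).
Longest linear sequence: 6 steps (steps 4, 5, 6, 7, 8, 9).

**Steps most likely to fail**

Step 8. The carbonylative union may lose out to direct, CO-free aryl–alkyl coupling, or stall at the crowded aroyl–palladium stage so that the borane is consumed by protodeboronation. The fallback sets out from 4 and 12 and returns at 14, forming the same C(=O)–CH2 bond by a Weinreb ketone synthesis. The aryllithium 5, made from 4 as in step 3, would be trapped with N-methoxy-N-methylcarbamoyl chloride to give N-methoxy-N-methyl-5,7-bis(methoxymethoxy)-2,2-dimethylchroman-6-carboxamide F1. Compound 12 would be hydroborated to 13 and oxidised (NaOH, H2O2) to 2-[4-methoxy-3-(methoxymethoxy)-5-(3-methylbut-2-en-1-yl)phenyl]ethanol F2. An Appel reaction (CBr4, PPh3, CH2Cl2) would give 5-(2-bromoethyl)-2-methoxy-1-(methoxymethoxy)-3-(3-methylbut-2-en-1-yl)benzene F3, and Mg in THF would give {2-[4-methoxy-3-(methoxymethoxy)-5-(3-methylbut-2-en-1-yl)phenyl]ethyl}magnesium bromide F4. Addition of F4 to F1, whose magnesium chelate should resist a second addition, would give 14 on aqueous work-up.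

Step 3. Deprotonation may compete at C8 (between the C7 MOM ether and the ring oxygen) and lead to a mixture of regioisomeric iodides. The fallback sets out from 1 and returns at 6, and fixes the regiochemistry by symmetry. Vilsmeier–Haack formylation of 1 (POCl3, DMF, then water) would give 2,4,6-trihydroxybenzaldehyde F5. Its only non-chelated hydroxyl, para to the formyl group, would be alkylated with 3-chloro-3-methylbut-1-yne (K2CO3, KI, CuI, acetone) to 2,6-dihydroxy-4-[(2-methylbut-3-yn-2-yl)oxy]benzaldehyde F6. Heating in xylene (aryl propargyl ether Claisen rearrangement, then hydrogen shift and electrocyclisation at either of the two equivalent ortho positions) would give 5,7-dihydroxy-2,2-dimethyl-2H-chromene-6-carbaldehyde F7. Hydrogenation (H2, Pd/C, EtOAc) would give 5,7-dihydroxy-2,2-dimethylchroman-6-carbaldehyde F8, and NaH/MOMCl would give 5,7-bis(methoxymethoxy)-2,2-dimethylchroman-6-carbaldehyde F9. Pinnick oxidation (NaClO2, NaH2PO4, 2-methylbut-2-ene) would give 5,7-bis(methoxymethoxy)-2,2-dimethylchroman-6-carboxylic acid F10. Ipso-iododecarboxylation of this electron-rich, doubly ortho-oxygenated acid (I2, K3PO4, MeCN, heat) would give 6.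

Step 6. Allylic transposition during the allyl transfer may give the branched 1,1-dimethylallyl isomer, and the aqueous base may erode the aldehyde. The fallback sets out from 9 and returns at 11. Suzuki–Miyaura coupling of 9 with allylboronic acid pinacol ester (PdCl2(dppf), CsF, THF, 65 °C), where no regiochemical question arises, would give 4-methoxy-3-(methoxymethoxy)-5-(prop-2-en-1-yl)benzaldehyde F11. Cross-metathesis of F11 with excess 2-methylbut-2-ene (second-generation Grubbs catalyst RuCl2(=CHPh)(PCy3)(H2IMes), CH2Cl2, 40 °C) would turn the allyl group into the prenyl group of 11.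

**Further compounds**

F1 | step 8 | N-methoxy-N-methyl-5,7-bis(methoxymethoxy)-2,2-dimethylchroman-6-carboxamide | CON(C)C(=O)c1c(OCOC)cc2OC(C)(C)CCc2c1OCOC
F2 | step 8 | 2-[4-methoxy-3-(methoxymethoxy)-5-(3-methylbut-2-en-1-yl)phenyl]ethanol | COCOc1cc(CCO)cc(CC=C(C)C)c1OC
F3 | step 8 | 5-(2-bromoethyl)-2-methoxy-1-(methoxymethoxy)-3-(3-methylbut-2-en-1-yl)benzene | COCOc1cc(CCBr)cc(CC=C(C)C)c1OC
F4 | step 8 | {2-[4-methoxy-3-(methoxymethoxy)-5-(3-methylbut-2-en-1-yl)phenyl]ethyl}magnesium bromide | COCOc1cc(CC[Mg]Br)cc(CC=C(C)C)c1OC
F5 | step 3 | 2,4,6-trihydroxybenzaldehyde | O=Cc1c(O)cc(O)cc1O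
F6 | step 3 | 2,6-dihydroxy-4-[(2-methylbut-3-yn-2-yl)oxy]benzaldehyde | C#CC(C)(C)Oc1cc(O)c(C=O)c(O)c1
F7 | step 3 | 5,7-dihydroxy-2,2-dimethyl-2H-chromene-6-carbaldehyde | CC1(C)C=Cc2c(O1)cc(O)c(C=O)c2O
F8 | step 3 | 5,7-dihydroxy-2,2-dimethylchroman-6-carbaldehyde | CC1(C)CCc2c(O1)cc(O)c(C=O)c2O
F9 | step 3 | 5,7-bis(methoxymethoxy)-2,2-dimethylchroman-6-carbaldehyde | COCOc1cc2OC(C)(C)CCc2c(OCOC)c1C=O
F10 | step 3 | 5,7-bis(methoxymethoxy)-2,2-dimethylchroman-6-carboxylic acid | COCOc1cc2OC(C)(C)CCc2c(OCOC)c1C(=O)O
F11 | step 6 | 4-methoxy-3-(methoxymethoxy)-5-(prop-2-en-1-yl)benzaldehyde | COCOc1cc(C=O)cc(CC=C)c1OC
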